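**Retrosynthetic overview**

1. Last step: cis-semihydrogenation of a 7-O-(1,1-dimethylpropargyl) ether unmasks the heat- and acid-labile 1,1-dimethylallyl ether.
2. Ring C is the only ring built (rings A and B are bought); it is closed at O1–C2 by a Mitsunobu reaction with inversion of an (R)-β-hydroxy ketone.
3. Key bond C2–C3: catalytic enantioselective Mukaiyama aldol addition of the silyl enol ether of the fully substituted ring A acetophenone to benzaldehyde.
4. The ring A ketone comes from 2,4-dihydroxyacetophenone by O-propargylation, Lindlar reduction, aromatic Claisen rearrangement (C-prenyl at C3) and a second O-propargylation.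

Assumption: the SMILES is read as the (2S)-flavanone; the chiral bis-phosphoramide of step 7 is treated as a purchased or separately prepared catalyst.

**Route**

Step 1
Reactants: 1 2,4-dihydroxyacetophenone; 2 3-chloro-3-methylbut-1-yne
Product: 3 1-[2-hydroxy-4-(2-methylbut-3-yn-2-yloxy)phenyl]ethan-1-one
Conditions: K2CO3, KI (cat.), CuI (cat.), acetone, 56 °C
Reagents that add atoms: none
Why: Copper-assisted O-propargylation (Williamson-type etherification with the tertiary propargylic chloride) occurs at the more acidic 4-OH, because the 2-OH is tied up in a hydrogen bond to the acetyl group.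

Step 2
Reactants: 3 1-[2-hydroxy-4-(2-methylbut-3-yn-2-yloxy)phenyl]ethan-1-one
Product: 4 1-[2-hydroxy-4-(2-methylbut-3-en-2-yloxy)phenyl]ethan-1-one
Conditions: H2 (1 atm), Pd/CaCO3 poisoned with Pb(OAc)2 (Lindlar catalyst), quinoline, EtOAc, rt
Reagents that add atoms: none
Why: Lindlar semihydrogenation stops at the terminal alkene and leaves the aryl ketone untouched.

Step 3
Reactants: 4 1-[2-hydroxy-4-(2-methylbut-3-en-2-yloxy)phenyl]ethan-1-one
Product: 5 1-[2,4-dihydroxy-3-(3-methylbut-2-en-1-yl)phenyl]ethan-1-one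
Conditions: N,N-diethylaniline, 140 °C
Reagents that add atoms: none
Why: Aromatic Claisen rearrangement; chelation of the 2-OH to the acetyl group localises the C3–C4 double bond, so the [3,3] shift goes to C3 with allyl inversion (1,1-dimethylallyl becomes prenyl) and the dienone rearomatises.

Step 4
Reactants: 5 1-[2,4-dihydroxy-3-(3-methylbut-2-en-1-yl)phenyl]ethan-1-one; 2 3-chloro-3-methylbut-1-yne
Product: 6 1-[2-hydroxy-3-(3-methylbut-2-en-1-yl)-4-(2-methylbut-3-yn-2-yloxy)phenyl]ethan-1-one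
Conditions: K2CO3, KI (cat.), CuI (cat.), acetone, 56 °C
Reagents that add atoms: none
Why: The same copper-assisted O-propargylation again selects the non-chelated 4-OH; the ether is carried as the robust alkyne until the last step.

Step 5
Reactants: 6 1-[2-hydroxy-3-(3-methylbut-2-en-1-yl)-4-(2-methylbut-3-yn-2-yloxy)phenyl]ethan-1-one
Product: 7 1-[2-(tert-butyldimethylsilyloxy)-3-(3-methylbut-2-en-1-yl)-4-(2-methylbut-3-yn-2-yloxy)phenyl]ethan-1-one
Conditions: TBSOTf, 2,6-lutidine, CH2Cl2, 0 °C → rt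
Reagents that add atoms: tert-butyldimethylsilyl trifluoromethanesulfonate, CC(C)(C)[Si](C)(C)OS(=O)(=O)C(F)(F)F
Why: O-silylation with the reactive silyl triflate overcomes the hindered, chelated phenol, and the weak base does not enolise the ketone.

Step 6
Reactants: 7 1-[2-(tert-butyldimethylsilyloxy)-3-(3-methylbut-2-en-1-yl)-4-(2-methylbut-3-yn-2-yloxy)phenyl]ethan-1-one
Product: 8 1-[2-(tert-butyldimethylsilyloxy)-3-(3-methylbut-2-en-1-yl)-4-(2-methylbut-3-yn-2-yloxy)phenyl]-1-(trimethylsilyloxy)ethene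
Conditions: TMSOTf, Et3N, CH2Cl2, 0 °C (pentane extraction, used crude)
Reagents that add atoms: trimethylsilyl trifluoromethanesulfonate, C[Si](C)(C)OS(=O)(=O)C(F)(F)F
Why: Soft enolisation gives the only possible silyl enol ether of the methyl ketone without a strong base, so the terminal alkyne C–H is not deprotonated.

Step 7
Reactants: 8 1-[2-(tert-butyldimethylsilyloxy)-3-(3-methylbut-2-en-1-yl)-4-(2-methylbut-3-yn-2-yloxy)phenyl]-1-(trimethylsilyloxy)ethene; 9 benzaldehyde
Product: 11 (3R)-1-[2-(tert-butyldimethylsilyloxy)-3-(3-methylbut-2-en-1-yl)-4-(2-methylbut-3-yn-2-yloxy)phenyl]-3-hydroxy-3-phenylpropan-1-one, via trichlorosilyl aldolate 10 (not isolated)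
Conditions: SiCl4 (1.5 equiv), (R,R)-bis-phosphoramide catalyst [two (R)-N,N'-dimethyl-1,1'-binaphthyl-2,2'-diamine phosphoramide units on an N,N'-dimethylpentane-1,5-diamine tether] (5 mol %), i-Pr2NEt (10 mol %), CH2Cl2, −78 °C; then sat. aq. NaHCO3, 0 °C
Reagents that add atoms: silicon tetrachloride, Cl[Si](Cl)(Cl)Cl (its SiCl3 group is held only by 10 and is lost on work-up)
Why: Catalytic enantioselective Mukaiyama aldol addition (Lewis-base-activated SiCl4, open transition state) joins the ring A fragment to benzaldehyde; the (R,R)-catalyst is expected to direct attack to the Re face of the aldehyde, setting C3 as R (to be confirmed by Mosher ester analysis, the (S,S)-catalyst being equally available).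

Step 8
Reactants: 11 (3R)-1-[2-(tert-butyldimethylsilyloxy)-3-(3-methylbut-2-en-1-yl)-4-(2-methylbut-3-yn-2-yloxy)phenyl]-3-hydroxy-3-phenylpropan-1-one
Product: 12 (3R)-3-hydroxy-1-[2-hydroxy-3-(3-methylbut-2-en-1-yl)-4-(2-methylbut-3-yn-2-yloxy)phenyl]-3-phenylpropan-1-one
Conditions: KHF2, MeOH, rt
Reagents that add atoms: none
Why: Fluoride-mediated desilylation cleaves the phenolic silyl ether under slightly acidic conditions, so the β-hydroxy ketone suffers neither retro-aldol cleavage nor dehydration and the stereocentre is untouched.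

Step 9
Reactants: 12 (3R)-3-hydroxy-1-[2-hydroxy-3-(3-methylbut-2-en-1-yl)-4-(2-methylbut-3-yn-2-yloxy)phenyl]-3-phenylpropan-1-one
Product: 13 (2S)-8-(3-methylbut-2-en-1-yl)-7-(2-methylbut-3-yn-2-yloxy)-2-phenyl-2,3-dihydro-4H-chromen-4-one
Conditions: PPh3, DIAD, THF, 0 °C → rt
Reagents that add atoms: none
Why: Intramolecular Mitsunobu etherification closes ring C: the chelated phenol displaces the alkoxyphosphonium group in a 6-exo-tet SN2 reaction with inversion, so the (R)-carbinol becomes (S)-C2.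

Step 10
Reactants: 13 (2S)-8-(3-methylbut-2-en-1-yl)-7-(2-methylbut-3-yn-2-yloxy)-2-phenyl-2,3-dihydro-4H-chromen-4-one
Product: 14 (2S)-7-(2-methylbut-3-en-2-yloxy)-8-(3-methylbut-2-en-1-yl)-2-phenyl-2,3-dihydro-4H-chromen-4-one (Griffinone C)
Conditions: H2 (1 atm), Pd/CaCO3 poisoned with Pb(OAc)2 (Lindlar catalyst), quinoline, EtOAc, rt
Reagents that add atoms: none
Why: Lindlar semihydrogenation reduces only the terminal alkyne under neutral conditions, sparing the prenyl group, the ketone and the benzylic C2–O bond, so C2 is not epimerised and the labile allyl ether is formed at room temperature.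

**Compound list**

1 | 2,4-dihydroxyacetophenone | CC(=O)c1ccc(O)cc1O | starting material
2 | 3-chloro-3-methylbut-1-yne | C#CC(C)(C)Cl | starting material
3 | 1-[2-hydroxy-4-(2-methylbut-3-yn-2-yloxy)phenyl]ethan-1-one | CC(=O)c1ccc(OC(C)(C)C#C)cc1O | intermediate
4 | 1-[2-hydroxy-4-(2-methylbut-3-en-2-yloxy)phenyl]ethan-1-one | CC(=O)c1ccc(OC(C)(C)C=C)cc1O | intermediate
5 | 1-[2,4-dihydroxy-3-(3-methylbut-2-en-1-yl)phenyl]ethan-1-one | CC(=O)c1ccc(O)c(CC=C(C)C)c1O | intermediate
6 | 1-[2-hydroxy-3-(3-methylbut-2-en-1-yl)-4-(2-methylbut-3-yn-2-yloxy)phenyl]ethan-1-one | CC(=O)c1ccc(OC(C)(C)C#C)c(CC=C(C)C)c1O | intermediate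
7 | 1-[2-(tert-butyldimethylsilyloxy)-3-(3-methylbut-2-en-1-yl)-4-(2-methylbut-3-yn-2-yloxy)phenyl]ethan-1-one | CC(=O)c1ccc(OC(C)(C)C#C)c(CC=C(C)C)c1O[Si](C)(C)C(C)(C)C | intermediate
8 | 1-[2-(tert-butyldimethylsilyloxy)-3-(3-methylbut-2-en-1-yl)-4-(2-methylbut-3-yn-2-yloxy)phenyl]-1-(trimethylsilyloxy)ethene | C=C(O[Si](C)(C)C)c1ccc(OC(C)(C)C#C)c(CC=C(C)C)c1O[Si](C)(C)C(C)(C)C | intermediate
9 | benzaldehyde | O=Cc1ccccc1 | starting material
10 | (3R)-1-[2-(tert-butyldimethylsilyloxy)-3-(3-methylbut-2-en-1-yl)-4-(2-methylbut-3-yn-2-yloxy)phenyl]-3-phenyl-3-(trichlorosilyloxy)propan-1-one (trichlorosilyl aldolate) | O=C(C[C@@H](O[Si](Cl)(Cl)Cl)c1ccccc1)c1ccc(OC(C)(C)C#C)c(CC=C(C)C)c1O[Si](C)(C)C(C)(C)C | intermediate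
11 | (3R)-1-[2-(tert-butyldimethylsilyloxy)-3-(3-methylbut-2-en-1-yl)-4-(2-methylbut-3-yn-2-yloxy)phenyl]-3-hydroxy-3-phenylpropan-1-one | O=C(C[C@@H](O)c1ccccc1)c1ccc(OC(C)(C)C#C)c(CC=C(C)C)c1O[Si](C)(C)C(C)(C)C | intermediate
12 | (3R)-3-hydroxy-1-[2-hydroxy-3-(3-methylbut-2-en-1-yl)-4-(2-methylbut-3-yn-2-yloxy)phenyl]-3-phenylpropan-1-one | O=C(C[C@@H](O)c1ccccc1)c1ccc(OC(C)(C)C#C)c(CC=C(C)C)c1O | intermediate
13 | (2S)-8-(3-methylbut-2-en-1-yl)-7-(2-methylbut-3-yn-2-yloxy)-2-phenyl-2,3-dihydro-4H-chromen-4-one | C#CC(C)(C)Oc1ccc2c(c1CC=C(C)C)O[C@H](c1ccccc1)CC2=O | intermediate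
14 | (2S)-7-(2-methylbut-3-en-2-yloxy)-8-(3-methylbut-2-en-1-yl)-2-phenyl-2,3-dihydro-4H-chromen-4-one (Griffinone C) | C=CC(C)(C)Oc1ccc2c(c1CC=C(C)C)O[C@H](c1ccccc1)CC2=O | target

**Summary**

Total step count: 10. Longest linear sequence: 10 steps (1 → 14).

**Steps most likely to fail**

Step 7 (enantioselective aldol). The hindered, electron-rich enol silane may react sluggishly or with lower enantioselectivity, and the facial sense must be confirmed. The fallback sets out from 6 and comes back at 11. Claisen–Schmidt aldol condensation of 6 with 9 (KOH, EtOH, rt) gives (2E)-1-[2-hydroxy-3-(3-methylbut-2-en-1-yl)-4-(2-methylbut-3-yn-2-yloxy)phenyl]-3-phenylprop-2-en-1-one F1. Silylation (TBSOTf, 2,6-lutidine, CH2Cl2) gives its 2'-O-tert-butyldimethylsilyl ether F2. Juliá–Colonna epoxidation (poly-L-leucine, urea–H2O2, DBU, THF, rt) gives the trans-(2R,3S)-epoxy ketone F3. Reductive cleavage of the Cα–O bond ((PhSe)2, NaBH4, AcOH, EtOH, 0 °C) leaves the benzylic C–O bond intact and delivers 11.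

Step 9 (Mitsunobu ring closure). E1cB loss of the activated β-oxygen would give the chalcone, which recloses to racemic flavanone. The fallback sets out from 6 and comes back at 13. The chalcone F1 (made as above) is cyclised by oxa-Michael addition (NaOAc, EtOH, reflux) to the racemic flavanone F4. Kinetic resolution by asymmetric transfer hydrogenation (RuCl[(R,R)-TsDPEN](p-cymene), HCO2H/Et3N, EtOAc, rt, to about 55% conversion) reduces the (2R)-enantiomer to the cis-(2R,4R)-flavan-4-ol F5. The unreacted (2S)-ketone 13 is separated by chromatography (at most 50% yield).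

Step 3 (Claisen rearrangement). Some migration to C5 and thermal cyclisation of the o-prenylphenol are possible. The fallback sets out from 1 and comes back at 5, replacing steps 1 to 3. The dianion of 1 is C-prenylated directly with 1-bromo-3-methylbut-2-ene in 10% aqueous KOH (0 °C → rt), which alkylates the carbon between the two oxygens. The yield is modest, and O-prenyl and 5-prenyl isomers are removed by chromatography; no new intermediate is formed.

**Further compounds**

F0 | step 3 | none | none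
F1 | step 7 | (2E)-1-[2-hydroxy-3-(3-methylbut-2-en-1-yl)-4-(2-methylbut-3-yn-2-yloxy)phenyl]-3-phenylprop-2-en-1-one | O=C(/C=C/c1ccccc1)c1ccc(OC(C)(C)C#C)c(CC=C(C)C)c1O
F2 | step 7 | (2E)-1-[2-(tert-butyldimethylsilyloxy)-3-(3-methylbut-2-en-1-yl)-4-(2-methylbut-3-yn-2-yloxy)phenyl]-3-phenylprop-2-en-1-one | O=C(/C=C/c1ccccc1)c1ccc(OC(C)(C)C#C)c(CC=C(C)C)c1O[Si](C)(C)C(C)(C)C
F3 | step 7 | [2-(tert-butyldimethylsilyloxy)-3-(3-methylbut-2-en-1-yl)-4-(2-methylbut-3-yn-2-yloxy)phenyl][(2R,3S)-3-phenyloxiran-2-yl]methanone | O=C([C@@H]1O[C@H]1c1ccccc1)c1ccc(OC(C)(C)C#C)c(CC=C(C)C)c1O[Si](C)(C)C(C)(C)C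
F4 | step 9 | racemic 8-(3-methylbut-2-en-1-yl)-7-(2-methylbut-3-yn-2-yloxy)-2-phenyl-2,3-dihydro-4H-chromen-4-one | C#CC(C)(C)Oc1ccc2c(c1CC=C(C)C)OC(c1ccccc1)CC2=O
F5 | step 9 | (2R,4R)-8-(3-methylbut-2-en-1-yl)-7-(2-methylbut-3-yn-2-yloxy)-2-phenyl-3,4-dihydro-2H-chromen-4-ol | C#CC(C)(C)Oc1ccc2c(c1CC=C(C)C)O[C@@H](c1ccccc1)C[C@H]2O
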